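The diquinane is cut back to ring A alone (pentalene numbering; ring A holds C1 to C3). Carbinol C6a carries OH between the ring A ketone C1 and the acyl carbon C6. It is therefore the 1,2-acyl-shift isomer of a 2-benzyl-2-hydroxy-5-styrylcyclohex-4-ene-1,3-dione, a 2-benzyl-5-styrylresorcinol hydroxylated at the benzylated carbon. A chiral Lewis acid moves C1 from C6 to C6a. In one operation the tautomerically symmetric six-membered ring contracts to cyclopentenone ring A, C6 becomes the exocyclic ketone and C6a is set. The precursor is the benzyl-protected dienol 13. Ring B follows from C5 aroylation and a vinylogous aldol condensation of C3a onto C4, which can only give the cis diquinane; a cold debenzylation ends the route.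

Key step: step 9

Remark: all seven phenols travel as benzyl ethers so that the end game is a cold debenzylation in place of an exhaustive room-temperature demethylation, which would risk Friedel–Crafts closure onto the dienone; which antipode of the N,N'-dioxide ligand delivers the R ketol is assumed to be settled by screening, both being accessible.

Step 1
Reactants: 1 3,5-dihydroxybenzaldehyde
Product: 2 3,5-bis(methoxymethoxy)benzaldehyde
Conditions: MOMCl, i-Pr2NEt, CH2Cl2, 0 °C to rt
Reagents that add atoms: chloromethyl methyl ether, COCCl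
Why: O-alkylation of both phenols with the α-chloro ether (MOM protection); these are the cooperating directing groups for step 4 and the only acid-labile phenol protection in the route, so the resorcinol can later be unmasked alone.

Step 2
Reactants: 2 3,5-bis(methoxymethoxy)benzaldehyde
Product: 3 1-(dimethoxymethyl)-3,5-bis(methoxymethoxy)benzene
Conditions: HC(OMe)3, PPTS (cat.), MeOH, rt
Reagents that add atoms: trimethyl orthoformate, COC(OC)OC; methanol, CO
Why: Acid-catalysed acetalisation driven by the orthoformate as water scavenger; the acetal shields the aldehyde from n-BuLi, and catalytic PPTS at room temperature should leave aryl MOM ethers intact.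

Step 3
Reactants: 4 [3,4,5-tris(benzyloxy)phenyl]methanol
Product: 5 5-(bromomethyl)-1,2,3-tris(benzyloxy)benzene
Conditions: PBr3, CH2Cl2, 0 °C
Reagents that add atoms: phosphorus tribromide, BrP(Br)Br
Why: Conversion of an electron-rich benzylic alcohol into its bromide (SN2 displacement of the phosphite ester by bromide); aryl benzyl ethers are inert.

Step 4
Reactants: 3 1-(dimethoxymethyl)-3,5-bis(methoxymethoxy)benzene; 5 5-(bromomethyl)-1,2,3-tris(benzyloxy)benzene
Product: 8 3,5-bis(methoxymethoxy)-4-[3,4,5-tris(benzyloxy)benzyl]benzaldehyde, via aryllithium 6 (not isolated), via benzylated acetal 7 (not isolated)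
Conditions: n-BuLi, THF, 0 °C; CuBr·SMe2 (10 mol%), then 5, −78 °C to rt; then 1 M aq HCl, THF, 0 °C
Reagents that add atoms: water, O
Why: Directed ortho-metalation, in which the two MOM ethers cooperate so that n-BuLi removes only the proton between them, the copper-assisted aryllithium displaces the benzylic bromide by SN2, and brief dilute acid hydrolyses the dimethyl acetal much faster than the aryl MOM ethers.

Step 5
Reactants: 9 1-(bromomethyl)-3,5-bis(benzyloxy)benzene
Product: 10 diethyl [3,5-bis(benzyloxy)benzyl]phosphonate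
Conditions: P(OEt)3, neat, 140 °C
Reagents that add atoms: triethyl phosphite, CCOP(OCC)OCC
Why: Michaelis–Arbuzov reaction, SN2 attack of the phosphite on the benzylic bromide followed by bromide-mediated dealkylation of the phosphonium salt.

Step 6
Reactants: 8 3,5-bis(methoxymethoxy)-4-[3,4,5-tris(benzyloxy)benzyl]benzaldehyde; 10 diethyl [3,5-bis(benzyloxy)benzyl]phosphonate
Product: 11 5-{(E)-2-[3,5-bis(benzyloxy)phenyl]ethenyl}-1,3-bis(methoxymethoxy)-2-[3,4,5-tris(benzyloxy)benzyl]benzene
Conditions: KOt-Bu, THF, 0 °C to rt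
Reagents that add atoms: none
Why: Horner–Wadsworth–Emmons olefination; the benzylphosphonate anion adds reversibly to the aromatic aldehyde, so the E stilbene should form with high selectivity, and benzyl and MOM ethers tolerate the base.

Step 7
Reactants: 11 5-{(E)-2-[3,5-bis(benzyloxy)phenyl]ethenyl}-1,3-bis(methoxymethoxy)-2-[3,4,5-tris(benzyloxy)benzyl]benzene
Product: 12 5-{(E)-2-[3,5-bis(benzyloxy)phenyl]ethenyl}-2-[3,4,5-tris(benzyloxy)benzyl]benzene-1,3-diol
Conditions: conc. HCl (cat.), MeOH–THF, 50 °C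
Reagents that add atoms: none
Why: Acid-catalysed transacetalisation of the two aryl MOM acetals to methanol; benzyl ethers and the stilbene are stable to dilute methanolic HCl, so only the resorcinol that is to be dearomatised is set free.

Step 8
Reactants: 12 5-{(E)-2-[3,5-bis(benzyloxy)phenyl]ethenyl}-2-[3,4,5-tris(benzyloxy)benzyl]benzene-1,3-diol
Product: 13 3-{(E)-2-[3,5-bis(benzyloxy)phenyl]ethenyl}-5,6-dihydroxy-6-[3,4,5-tris(benzyloxy)benzyl]cyclohexa-2,4-dien-1-one (enol form of the 2-benzyl-2-hydroxy-5-styrylcyclohex-4-ene-1,3-dione; racemic and stereolabile)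
Conditions: SIBX (IBX stabilised by benzoic and isophthalic acids, 1.1 equiv), THF, rt; aqueous work-up at pH 4; used at once
Reagents that add atoms: 2-iodoxybenzoic acid (IBX), O=C1OI(=O)(O)c2ccccc12
Why: Hydroxylative phenol dearomatisation, in which a resorcinol OH exchanges onto pentavalent iodine and oxygen is delivered intramolecularly to the benzyl-bearing ortho carbon flanked by both oxygens, giving the 6-hydroxycyclohexa-2,4-dienone that stays as a vinylogous acid; the new carbinol carbon is stereolabile because the two enol tautomers are mirror images, so nothing has to be controlled here.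

Step 9
Reactants: 13 3-{(E)-2-[3,5-bis(benzyloxy)phenyl]ethenyl}-5,6-dihydroxy-6-[3,4,5-tris(benzyloxy)benzyl]cyclohexa-2,4-dien-1-one
Product: 14 (5R)-3-{(E)-2-[3,5-bis(benzyloxy)phenyl]ethenyl}-5-hydroxy-5-{2-[3,4,5-tris(benzyloxy)phenyl]acetyl}cyclopent-2-en-1-one
Conditions: Sc(OTf)3 (10 mol%), chiral N,N'-dioxide ligand PiPr2 [1,1'-(propane-1,3-diyl)bis(2-(2,6-diisopropylphenylcarbamoyl)piperidine 1-oxide)] (11 mol%) of the handedness required for the R ketol, 4 Å MS, CH2Cl2, 0 to 30 °C
Reagents that add atoms: none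
Why: Proposed new method: with the pentalene numbering carried back into 13 (carbinol carbon C6, flanking ring carbonyl carbons C1 and C6a), the Sc(OTf)3–N,N'-dioxide complex should bind the keto tautomer as a five-membered chelate through the C6 oxygen and the non-conjugated carbonyl C6a, whereupon the enone acyl carbon C1 shifts from C6 to C6a and C6 becomes the exocyclic ketone (Lewis acid-promoted α-ketol rearrangement). The closest known reaction types are the magnesium-assisted contraction of hop α-acids to iso-α-acids and N,N'-dioxide/Lewis acid-catalysed enantioselective α-ketol rearrangements of simple α-hydroxy ketones; choosing between two enantiotopic acyl groups of a dearomatised resorcinol is the new element. Ring A is closed by ring contraction and not by an end-to-end cyclisation: a suprafacial 1,2-acyl shift through a three-centre transition state makes C1–C6a as C1–C6 breaks. C6a is set by the catalyst alone, because 13 racemises through its mirror-symmetric dienol and the chiral pocket decides which of the two enantiotopic carbonyls becomes the chelated acceptor (a dynamic kinetic desymmetrisation that should lead to the R ketol). The step needs acyl migration in preference to benzyl migration and needs the CH2-flanked carbonyl as acceptor; the higher migratory aptitude of an acyl group, the vicinal dione that a benzyl shift would create and the greater electrophilicity of the non-conjugated carbonyl should secure this, and the reaction is to be stopped at full conversion because a second shift of the exocyclic acyl would erode the enantiomeric purity.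

Step 10
Reactants: 14 (5R)-3-{(E)-2-[3,5-bis(benzyloxy)phenyl]ethenyl}-5-hydroxy-5-{2-[3,4,5-tris(benzyloxy)phenyl]acetyl}cyclopent-2-en-1-one
Product: 15 (5R)-3-{(E)-2-[3,5-bis(benzyloxy)phenyl]ethenyl}-5-(triethylsilyloxy)-5-{2-[3,4,5-tris(benzyloxy)phenyl]acetyl}cyclopent-2-en-1-one
Conditions: TESOTf, 2,6-lutidine, CH2Cl2, −78 to 0 °C
Reagents that add atoms: triethylsilyl trifluoromethanesulfonate, CC[Si](CC)(CC)OS(=O)(=O)C(F)(F)F
Why: Silylation of the tertiary alcohol with a silyl triflate and a hindered pyridine base; capping the α-ketol shuts off any further acyl shift, O-acylation in step 12, and hemiketal or 3(2H)-furanone formation once the C4 carbonyl is in place.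

Step 11
Reactants: 16 3,5-bis(benzyloxy)benzoic acid
Product: 17 3,5-bis(benzyloxy)benzoyl chloride
Conditions: (COCl)2, DMF (cat.), CH2Cl2, 0 °C to rt
Reagents that add atoms: oxalyl chloride, O=C(Cl)C(=O)Cl
Why: Acid chloride formation through the catalytic chloroiminium (Vilsmeier-type) species; benzyl ethers are unaffected.

Step 12
Reactants: 15 (5R)-3-{(E)-2-[3,5-bis(benzyloxy)phenyl]ethenyl}-5-(triethylsilyloxy)-5-{2-[3,4,5-tris(benzyloxy)phenyl]acetyl}cyclopent-2-en-1-one; 17 3,5-bis(benzyloxy)benzoyl chloride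
Product: 18 1-[3,5-bis(benzyloxy)phenyl]-3-[(1S)-4-{(E)-2-[3,5-bis(benzyloxy)phenyl]ethenyl}-2-oxo-1-(triethylsilyloxy)cyclopent-3-en-1-yl]-2-[3,4,5-tris(benzyloxy)phenyl]propane-1,3-dione (C5 epimers and enol forms; C6a unchanged in space, descriptor S by priority change)
Conditions: MgBr2·OEt2, i-Pr2NEt, CH2Cl2, 0 °C to rt
Reagents that add atoms: none
Why: Soft-enolisation Claisen-type C-acylation, in which MgBr2 chelates the C6 ketone so that the amine can remove a benzylic C5 proton, the magnesium enolate is C-acylated by 17, and the product is parked as its magnesium diketonate against a second acylation; C5 is the only α-carbon able to enolise because C6a is quaternary.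

Step 13
Reactants: 18 1-[3,5-bis(benzyloxy)phenyl]-3-[(1S)-4-{(E)-2-[3,5-bis(benzyloxy)phenyl]ethenyl}-2-oxo-1-(triethylsilyloxy)cyclopent-3-en-1-yl]-2-[3,4,5-tris(benzyloxy)phenyl]propane-1,3-dione
Product: 20 (3aS,6aS)-4-[3,5-bis(benzyloxy)phenyl]-3-{(E)-2-[3,5-bis(benzyloxy)phenyl]ethenyl}-6a-(triethylsilyloxy)-5-[3,4,5-tris(benzyloxy)phenyl]-3a,6a-dihydropentalene-1,6-dione, via aldol adduct 19 (not isolated)
Conditions: DBU, 4 Å MS, MeCN, 60 °C
Reagents that add atoms: none
Why: Intramolecular vinylogous aldol condensation, in which DBU reversibly removes a C3a proton (γ to the C1 enone), the dienolate adds through C3a to the C4 aryl ketone in a 5-exo-trig closure of ring B, and E1cB loss of water across C4–C5 makes the enone irreversibly; the new C3a stereocentre is dictated by C6a, since the C6 side chain can reach C3a only from its own face and a trans-fused bicyclo[3.3.0]octadienone is out of reach, so the fusion must be cis.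

Step 14
Reactants: 20 (3aS,6aS)-4-[3,5-bis(benzyloxy)phenyl]-3-{(E)-2-[3,5-bis(benzyloxy)phenyl]ethenyl}-6a-(triethylsilyloxy)-5-[3,4,5-tris(benzyloxy)phenyl]-3a,6a-dihydropentalene-1,6-dione
Product: 22 (3aS,6aS)-4-(3,5-dihydroxyphenyl)-3-[(E)-2-(3,5-dihydroxyphenyl)ethenyl]-6a-hydroxy-5-(3,4,5-trihydroxyphenyl)-3a,6a-dihydropentalene-1,6-dione, via heptaphenol silyl ether 21 (not isolated)
Conditions: BCl3, C6HMe5, CH2Cl2, −78 °C; then MeOH, −78 °C to rt
Reagents that add atoms: none
Why: Lewis acid debenzylation with a non-basic cation scavenger, in which BCl3 cleaves the seven aryl benzyl ethers at −78 °C while pentamethylbenzene traps the benzyl cations, and the methanolic HCl formed on quenching removes the tertiary triethylsilyl ether; neither stereocentre can ionise or epimerise, C6a being flanked by two carbonyls and C3a being locked cis.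

Compound list
1 | 3,5-dihydroxybenzaldehyde | O=Cc1cc(O)cc(O)c1 | starting material
2 | 3,5-bis(methoxymethoxy)benzaldehyde | O=Cc1cc(OCOC)cc(OCOC)c1 | intermediate
3 | 1-(dimethoxymethyl)-3,5-bis(methoxymethoxy)benzene | COC(OC)c1cc(OCOC)cc(OCOC)c1 | intermediate
4 | [3,4,5-tris(benzyloxy)phenyl]methanol | OCc1cc(OCc2ccccc2)c(OCc2ccccc2)c(OCc2ccccc2)c1 | starting material
5 | 5-(bromomethyl)-1,2,3-tris(benzyloxy)benzene | BrCc1cc(OCc2ccccc2)c(OCc2ccccc2)c(OCc2ccccc2)c1 | intermediate
6 | [4-(dimethoxymethyl)-2,6-bis(methoxymethoxy)phenyl]lithium | COCOc1cc(C(OC)OC)cc(OCOC)c1[Li] | intermediate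
7 | 5-(dimethoxymethyl)-1,3-bis(methoxymethoxy)-2-[3,4,5-tris(benzyloxy)benzyl]benzene | COCOc1cc(C(OC)OC)cc(OCOC)c1Cc1cc(OCc2ccccc2)c(OCc2ccccc2)c(OCc2ccccc2)c1 | intermediate
8 | 3,5-bis(methoxymethoxy)-4-[3,4,5-tris(benzyloxy)benzyl]benzaldehyde | COCOc1cc(C=O)cc(OCOC)c1Cc1cc(OCc2ccccc2)c(OCc2ccccc2)c(OCc2ccccc2)c1 | intermediate
9 | 1-(bromomethyl)-3,5-bis(benzyloxy)benzene | BrCc1cc(OCc2ccccc2)cc(OCc2ccccc2)c1 | starting material
10 | diethyl [3,5-bis(benzyloxy)benzyl]phosphonate | CCOP(=O)(OCC)Cc1cc(OCc2ccccc2)cc(OCc2ccccc2)c1 | intermediate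
11 | 5-{(E)-2-[3,5-bis(benzyloxy)phenyl]ethenyl}-1,3-bis(methoxymethoxy)-2-[3,4,5-tris(benzyloxy)benzyl]benzene | COCOc1cc(/C=C/c2cc(OCc3ccccc3)cc(OCc3ccccc3)c2)cc(OCOC)c1Cc1cc(OCc2ccccc2)c(OCc2ccccc2)c(OCc2ccccc2)c1 | intermediate
12 | 5-{(E)-2-[3,5-bis(benzyloxy)phenyl]ethenyl}-2-[3,4,5-tris(benzyloxy)benzyl]benzene-1,3-diol | Oc1cc(/C=C/c2cc(OCc3ccccc3)cc(OCc3ccccc3)c2)cc(O)c1Cc1cc(OCc2ccccc2)c(OCc2ccccc2)c(OCc2ccccc2)c1 | intermediate
13 | 3-{(E)-2-[3,5-bis(benzyloxy)phenyl]ethenyl}-5,6-dihydroxy-6-[3,4,5-tris(benzyloxy)benzyl]cyclohexa-2,4-dien-1-one (enol of the 2-benzyl-2-hydroxy-5-styrylcyclohex-4-ene-1,3-dione; racemic, stereolabile) | O=C1C=C(/C=C/c2cc(OCc3ccccc3)cc(OCc3ccccc3)c2)C=C(O)C1(O)Cc1cc(OCc2ccccc2)c(OCc2ccccc2)c(OCc2ccccc2)c1 | intermediate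
14 | (5R)-3-{(E)-2-[3,5-bis(benzyloxy)phenyl]ethenyl}-5-hydroxy-5-{2-[3,4,5-tris(benzyloxy)phenyl]acetyl}cyclopent-2-en-1-one | O=C1C=C(/C=C/c2cc(OCc3ccccc3)cc(OCc3ccccc3)c2)C[C@@]1(O)C(=O)Cc1cc(OCc2ccccc2)c(OCc2ccccc2)c(OCc2ccccc2)c1 | intermediate
15 | (5R)-3-{(E)-2-[3,5-bis(benzyloxy)phenyl]ethenyl}-5-(triethylsilyloxy)-5-{2-[3,4,5-tris(benzyloxy)phenyl]acetyl}cyclopent-2-en-1-one | O=C1C=C(/C=C/c2cc(OCc3ccccc3)cc(OCc3ccccc3)c2)C[C@@]1(O[Si](CC)(CC)CC)C(=O)Cc1cc(OCc2ccccc2)c(OCc2ccccc2)c(OCc2ccccc2)c1 | intermediate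
16 | 3,5-bis(benzyloxy)benzoic acid | OC(=O)c1cc(OCc2ccccc2)cc(OCc2ccccc2)c1 | starting material
17 | 3,5-bis(benzyloxy)benzoyl chloride | ClC(=O)c1cc(OCc2ccccc2)cc(OCc2ccccc2)c1 | intermediate
18 | 1-[3,5-bis(benzyloxy)phenyl]-3-[(1S)-4-{(E)-2-[3,5-bis(benzyloxy)phenyl]ethenyl}-2-oxo-1-(triethylsilyloxy)cyclopent-3-en-1-yl]-2-[3,4,5-tris(benzyloxy)phenyl]propane-1,3-dione (C5 epimers and enol forms) | O=C1C=C(/C=C/c2cc(OCc3ccccc3)cc(OCc3ccccc3)c2)C[C@@]1(O[Si](CC)(CC)CC)C(=O)C(c1cc(OCc2ccccc2)c(OCc2ccccc2)c(OCc2ccccc2)c1)C(=O)c1cc(OCc2ccccc2)cc(OCc2ccccc2)c1 | intermediate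
19 | cis-fused 4-[3,5-bis(benzyloxy)phenyl]-3-{(E)-2-[3,5-bis(benzyloxy)phenyl]ethenyl}-4-hydroxy-6a-(triethylsilyloxy)-5-[3,4,5-tris(benzyloxy)phenyl]-3a,4,5,6a-tetrahydropentalene-1,6-dione (C4 and C5 diastereomers) | O=C1C=C(/C=C/c2cc(OCc3ccccc3)cc(OCc3ccccc3)c2)[C@H]2C(O)(c3cc(OCc4ccccc4)cc(OCc4ccccc4)c3)C(c3cc(OCc4ccccc4)c(OCc4ccccc4)c(OCc4ccccc4)c3)C(=O)[C@@]12O[Si](CC)(CC)CC | intermediate
20 | (3aS,6aS)-4-[3,5-bis(benzyloxy)phenyl]-3-{(E)-2-[3,5-bis(benzyloxy)phenyl]ethenyl}-6a-(triethylsilyloxy)-5-[3,4,5-tris(benzyloxy)phenyl]-3a,6a-dihydropentalene-1,6-dione | O=C1C=C(/C=C/c2cc(OCc3ccccc3)cc(OCc3ccccc3)c2)[C@H]2C(c3cc(OCc4ccccc4)cc(OCc4ccccc4)c3)=C(c3cc(OCc4ccccc4)c(OCc4ccccc4)c(OCc4ccccc4)c3)C(=O)[C@@]12O[Si](CC)(CC)CC | intermediate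
21 | (3aS,6aS)-4-(3,5-dihydroxyphenyl)-3-[(E)-2-(3,5-dihydroxyphenyl)ethenyl]-6a-(triethylsilyloxy)-5-(3,4,5-trihydroxyphenyl)-3a,6a-dihydropentalene-1,6-dione | O=C1C=C(/C=C/c2cc(O)cc(O)c2)[C@H]2C(c3cc(O)cc(O)c3)=C(c3cc(O)c(O)c(O)c3)C(=O)[C@@]12O[Si](CC)(CC)CC | intermediate
22 | (3aS,6aS)-4-(3,5-dihydroxyphenyl)-3-[(E)-2-(3,5-dihydroxyphenyl)ethenyl]-6a-hydroxy-5-(3,4,5-trihydroxyphenyl)-3a,6a-dihydropentalene-1,6-dione (CNP0306657.1) | O=C1C=C(/C=C/c2cc(O)cc(O)c2)[C@H]2C(c3cc(O)cc(O)c3)=C(c3cc(O)c(O)c(O)c3)C(=O)[C@@]12O | target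

Totals
Total step count: 14. Longest linear sequence: 11 steps (1 to 22 through steps 1, 2, 4, 6, 7, 8, 9, 10, 12, 13 and 14); steps 3, 5 and 11 prepare the three side fragments.

Steps most likely to fail, with fallbacks

Step 9 (labelled step). The catalyst may discriminate poorly between the two enantiotopic ring acyl carbons. The enantiomeric purity may erode through a later shift of the exocyclic acyl group in the product. The substrate may also rest as its stabilised dienol bound to scandium without contracting. The fallback gives up catalytic stereocontrol and uses known chemistry. Setting out from 13, the contraction would be run under the achiral, magnesium-assisted conditions established for the hop α-acid to iso-α-acid isomerisation (MgBr2·OEt2, Et3N, CH2Cl2, rt to 40 °C). This should give the racemic ketol F1. Resolution of F1 by preparative HPLC on an amylose tris(3,5-dimethylphenylcarbamate) stationary phase would return the route to 14.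

Step 8. Oxygen transfer may go to the unsubstituted ortho carbons, the vinylogous acid may be oxidised further, or the ortho-quinol may dimerise by [4+2] cycloaddition during isolation. The fallback replaces intramolecular oxygen delivery by a Wessely acetoxylation. Setting out from 12, Pb(OAc)4 in AcOH–CH2Cl2 at 0 °C should give the ortho-quinol acetate F2, which is capped at the carbinol oxygen and can be purified and stored. Methanolysis of the activated tertiary acetate (K2CO3, MeOH, 0 °C) directly before step 9 would return the route to 13.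

Step 13. The substrate may be parked as the C5-deprotonated diketonate, whose C4 carbon is no longer electrophilic. Adventitious water may cleave the diketone in a retro-Claisen sense, or the ring A dienolate may expel the silyloxy group. The fallback avoids free enolates and closes the ring in two stages. Setting out from 18, TMSOTf and Et3N in CH2Cl2 at 0 °C should give the tris-silyl ether F3, in which ring A is a 1-silyloxycyclopenta-1,3-diene and the diketone is an O-silyl enol ether. BF3·OEt2 or catalytic TMSOTf at −78 °C should then bring about an intramolecular vinylogous Mukaiyama aldol addition of C3a to C4. Aqueous acid work-up would give the β-hydroxy ketone 19, this time isolated. Dehydration of 19 with MsCl and Et3N would return the route to 20.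

Further compounds
F1 | step 9 | racemic 3-{(E)-2-[3,5-bis(benzyloxy)phenyl]ethenyl}-5-hydroxy-5-{2-[3,4,5-tris(benzyloxy)phenyl]acetyl}cyclopent-2-en-1-one | O=C1C=C(/C=C/c2cc(OCc3ccccc3)cc(OCc3ccccc3)c2)CC1(O)C(=O)Cc1cc(OCc2ccccc2)c(OCc2ccccc2)c(OCc2ccccc2)c1
F2 | step 8 | 6-acetoxy-3-{(E)-2-[3,5-bis(benzyloxy)phenyl]ethenyl}-5-hydroxy-6-[3,4,5-tris(benzyloxy)benzyl]cyclohexa-2,4-dien-1-one | O=C1C=C(/C=C/c2cc(OCc3ccccc3)cc(OCc3ccccc3)c2)C=C(O)C1(OC(C)=O)Cc1cc(OCc2ccccc2)c(OCc2ccccc2)c(OCc2ccccc2)c1
F3 | step 13 | tris-silyl ether of 18: ring A as 1-(trimethylsilyloxy)cyclopenta-1,3-diene, diketone as O-trimethylsilyl enol ether (drawn on the C6 oxygen), C6a triethylsilyl ether | C[Si](C)(C)OC1=CC(/C=C/c2cc(OCc3ccccc3)cc(OCc3ccccc3)c2)=C[C@@]1(O[Si](CC)(CC)CC)C(O[Si](C)(C)C)=C(c1cc(OCc2ccccc2)c(OCc2ccccc2)c(OCc2ccccc2)c1)C(=O)c1cc(OCc2ccccc2)cc(OCc2ccccc2)c1
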